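**Retrosynthetic overview** (dictyol numbering: C1/C5 ring fusion, C3=C4(Me), C6–O, C7, C8, C9–O, C10(=CH2); side chain C11(Me)–C12(O)–C13(O)–C14=C15)
1. Target 33 ⇐ (desilylation, diacetylation) diol 31 ⇐ C11–C12: secondary boronic ester 22 (boron on C11) + trans-lithiated alkenyl epoxide from 26 (C12–C15), by 1,2-metallate rearrangement and C–B oxidation.
2. Enabling feature: C11 is a methyl-bearing methine exocyclic to the seven-membered ring (on C7) and directly bonded to the syn-1,2-diol C12/C13; boron on C11 and an epoxide spanning C12–C13 deliver the bond, the C12 stereocentre and both diol oxygens.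
3. 22 ⇐ ethylidene insertion into the C7–B bond of 17 ⇐ seven-membered ring by Nozaki–Hiyama–Kishi closure (C9–C10) of 15; C7–B from Cu-catalysed β-borylation of enoate 12.
4. 12 ⇐ cyclopentenone 5 (C1 from chiral-pool enone 1) by α′-aldol (C5–C6) and conversion of the ring ketone into the C3=C4 methyl alkene.
5. Ring order: five-membered ring present from the start; seven-membered ring closed in step 9; the key step closes no ring.

Key step: step 16

Assumption: (S)-1 is purchasable (both enantiomers are sold), and all organometallic, enolate and hydride steps are quenched with water, so spent metals end as hydroxides.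

**Step 1**
Reactants: 1 (S)-4-[(tert-butyldimethylsilyl)oxy]cyclopent-2-en-1-one; 2 (1-bromoethenyl)trimethylsilane
Product: 5 (S)-4-[1-(trimethylsilyl)ethenyl]cyclopent-2-en-1-one, via vinylmagnesium reagent 3 (not isolated), via silyloxy ketone 4 (not isolated)
Conditions: 2, Mg, THF, rt; then 1, CuBr·SMe2 (10 mol %), THF, −78 °C; H2O; then DBU, CH2Cl2, 0 °C → rt
Reagents that add atoms: none
Why: Copper-catalysed 1,4-addition of the Grignard reagent should occur anti to the C4 silyloxy group (fixing the future C1), and E1cB loss of silanol then gives the transposed enone, the usual chirality relay of 4-silyloxycyclopentenones.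

**Step 2**
Reactants: 5; 6 ethyl (E)-4-oxobut-2-enoate
Product: 8 ethyl (2E,4R)-4-hydroxy-4-{(1R,5R)-2-oxo-5-[1-(trimethylsilyl)ethenyl]cyclopent-3-en-1-yl}but-2-enoate, via lithium dienolate 7 (not isolated)
Conditions: LDA, THF, −78 °C; then 6, −78 °C; H2O
Reagents that add atoms: none
Why: Kinetic α′-deprotonation gives the cross-conjugated enolate, which should add 1,2 to the aldehyde through a Zimmerman–Traxler chair (aldol addition): attack anti to the neighbouring silylvinyl group sets C5 trans to C1, and the fixed E(O)-enolate geometry should favour the anti aldol (C6), any syn isomer being removed by chromatography.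

**Step 3**
Reactants: 8
Product: 9 ethyl (2E,4R)-4-[(tert-butyldimethylsilyl)oxy]-4-{(1R,5R)-2-oxo-5-[1-(trimethylsilyl)ethenyl]cyclopent-3-en-1-yl}but-2-enoate
Conditions: TBSOTf, 2,6-lutidine, CH2Cl2, −78 → 0 °C
Reagents that add atoms: tert-butyldimethylsilyl trifluoromethanesulfonate, CC(C)(C)[Si](C)(C)OS(=O)(=O)C(F)(F)F
Why: Silylation of the secondary alcohol blocks retro-aldol and dehydration and does not touch a stereocentre.

**Step 4**
Reactants: 9
Product: 11 enol triflate, ethyl (2E,4R)-4-[(tert-butyldimethylsilyl)oxy]-4-{(1R,5R)-2-[(trifluoromethylsulfonyl)oxy]-5-[1-(trimethylsilyl)ethenyl]cyclopent-2-en-1-yl}but-2-enoate, via triethylsilyl enol ether 10 (not isolated)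
Conditions: Et3SiH, RhCl(PPh3)3 (2 mol %), THF, 50 °C; then CsF, PhNTf2, DME, rt
Reagents that add atoms: N-phenylbis(trifluoromethanesulfonimide), O=S(=O)(N(c1ccccc1)S(=O)(=O)C(F)(F)F)C(F)(F)F
Why: Rh-catalysed 1,4-hydrosilylation of the cyclopentenone (more reactive than the enoate) gives the enol silane regiospecifically on the C3 side, and fluoride-mediated O-triflation transfers that regiochemistry to the vinyl triflate.

**Step 5**
Reactants: 11
Product: 12 ethyl (2E,4R)-4-[(tert-butyldimethylsilyl)oxy]-4-{(1S,5R)-2-methyl-5-[1-(trimethylsilyl)ethenyl]cyclopent-2-en-1-yl}but-2-enoate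
Conditions: MeZnCl, Pd(PPh3)4 (5 mol %), THF, rt → 50 °C
Reagents that add atoms: methylzinc chloride, C[Zn]Cl
Why: Negishi coupling of the vinyl triflate installs the C4 methyl group on the C3=C4 alkene without affecting the ester, the enoate or the vinylsilane.

**Step 6**
Reactants: 12
Product: 13 ethyl (3R,4R)-4-[(tert-butyldimethylsilyl)oxy]-4-{(1S,5R)-2-methyl-5-[1-(trimethylsilyl)ethenyl]cyclopent-2-en-1-yl}-3-(4,4,5,5-tetramethyl-1,3,2-dioxaborolan-2-yl)butanoate
Conditions: B2pin2, CuCl (5 mol %), Josiphos-type ligand (matched enantiomer, 5 mol %), NaOtBu (7 mol %), MeOH (2 equiv), THF, rt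
Reagents that add atoms: bis(pinacolato)diboron, CC1(C)OB(OC1(C)C)B1OC(C)(C)C(C)(C)O1
Why: Cu(I)-catalysed conjugate borylation of the (E)-γ-silyloxy enoate should place boron at C7 anti to the C6 silyloxy group (Felkin–Anh-type 1,2-induction reinforced by the matched ligand) and leaves the unactivated alkenes untouched.

**Step 7**
Reactants: 13
Product: 14 ethyl (3R,4R)-4-[(tert-butyldimethylsilyl)oxy]-4-[(1S,5R)-5-(1-iodoethenyl)-2-methylcyclopent-2-en-1-yl]-3-(4,4,5,5-tetramethyl-1,3,2-dioxaborolan-2-yl)butanoate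
Conditions: NIS, MeCN/ClCH2CN (4:1), 0 °C, dark
Reagents that add atoms: N-iodosuccinimide, O=C1CCC(=O)N1I
Why: ipso-Iododesilylation of the vinylsilane (β-silyl cation stabilisation makes it the most nucleophilic alkene) gives the 2-iodoalkene needed for ring closure.

**Step 8**
Reactants: 14
Product: 15 (3R,4R)-4-[(tert-butyldimethylsilyl)oxy]-4-[(1S,5R)-5-(1-iodoethenyl)-2-methylcyclopent-2-en-1-yl]-3-(4,4,5,5-tetramethyl-1,3,2-dioxaborolan-2-yl)butanal
Conditions: DIBAL-H, CH2Cl2, −78 °C; H2O
Reagents that add atoms: none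
Why: Partial reduction of the ethyl ester stops at the aldehyde through the stable tetrahedral aluminate at −78 °C, and the boronic ester and vinyl iodide tolerate DIBAL-H.

**Step 9**
Reactants: 15
Product: 16 bicyclic allylic alcohol (1R,5S,6R,7R,9R)-6-[(tert-butyldimethylsilyl)oxy]-4-methyl-10-methylidene-7-(pinacolboryl)bicyclo[5.3.0]dec-3-en-9-ol (dictyol numbering)
Conditions: CrCl2 (8 equiv), NiCl2 (1 mol %), DMSO/THF, rt, 5 mM; H2O
Reagents that add atoms: none
Why: Intramolecular Nozaki–Hiyama–Kishi addition of the alkenylchromium to the aldehyde closes the seven-membered ring (C9–C10) and creates the exocyclic methylene carbinol; C9 should form with its C–O bond pseudo-axial (avoiding A(1,3) strain with the methylene) and hence trans to the equatorial C7 boryl group.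

**Step 10**
Reactants: 16
Product: 17 (1R,5S,6R,7R,9R)-6,9-bis[(tert-butyldimethylsilyl)oxy]-4-methyl-10-methylidene-7-(pinacolboryl)bicyclo[5.3.0]dec-3-ene
Conditions: TBSOTf, 2,6-lutidine, CH2Cl2, −78 → 0 °C
Reagents that add atoms: tert-butyldimethylsilyl trifluoromethanesulfonate, CC(C)(C)[Si](C)(C)OS(=O)(=O)C(F)(F)F
Why: Silylation removes the only acidic and boron-coordinating group before the organolithium steps.

**Step 11**
Reactants: 18 2,4,6-triisopropylbenzoic acid
Product: 19 ethyl 2,4,6-triisopropylbenzoate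
Conditions: EtI, K2CO3, DMF, rt
Reagents that add atoms: iodoethane, CCI
Why: SN2 O-alkylation of the carboxylate gives the hindered benzoate that serves as directing and leaving group in the next step.

**Step 12**
Reactants: 19; 17
Product: 22 (1R,5S,6R,7S,9R)-6,9-bis[(tert-butyldimethylsilyl)oxy]-4-methyl-10-methylidene-7-[(1R)-1-(pinacolboryl)ethyl]bicyclo[5.3.0]dec-3-ene, via α-lithiated benzoate 20 (not isolated), via boronate complex 21 (not isolated)
Conditions: 19, s-BuLi, (−)-sparteine, Et2O, −78 °C, 5 h; then 17, −78 °C → reflux; H2O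
Reagents that add atoms: none
Why: Sparteine-mediated asymmetric deprotonation gives the configurationally stable (S)-α-lithio benzoate, which is borylated with retention and undergoes 1,2-metallate rearrangement (lithiation–borylation homologation) with inversion at the carbenoid carbon and retention at migrating C7, so C11 is set by the reagent.

**Step 13**
Reactants: 23 (E)-3-(tributylstannyl)prop-2-en-1-ol
Product: 24 [(2S,3S)-3-(tributylstannyl)oxiran-2-yl]methanol
Conditions: t-BuOOH, Ti(OiPr)4 (cat.), L-(+)-DIPT (cat.), 4 Å MS, CH2Cl2, −20 °C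
Reagents that add atoms: tert-butyl hydroperoxide, CC(C)(C)OO
Why: Sharpless asymmetric epoxidation of the (E)-allylic alcohol with the L-(+)-tartrate delivers oxygen to the face that gives the (2S,3S)-trans-epoxide, which fixes the future C13.

**Step 14**
Reactants: 24
Product: 25 (2S,3S)-3-(tributylstannyl)oxirane-2-carbaldehyde
Conditions: Dess–Martin periodinane, pyridine, CH2Cl2, 0 °C
Reagents that add atoms: none
Why: Buffered hypervalent-iodine oxidation gives the epoxy aldehyde without epimerisation or epoxide opening.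

**Step 15**
Reactants: 25
Product: 26 tributyl[(2S,3S)-3-(2-methylprop-1-en-1-yl)oxiran-2-yl]stannane
Conditions: i-PrPPh3I, n-BuLi, THF, 0 °C; then 25, −78 → 0 °C
Reagents that add atoms: isopropyltriphenylphosphonium iodide, CC(C)[P+](c1ccccc1)(c1ccccc1)c1ccccc1.[I-]
Why: Wittig olefination with the isopropylidene ylide installs the C14=C15 alkene, and the symmetrical ylide raises no E/Z issue.

**Step 16**
Reactants: 26; 22
Product: 31 (1R,5S,6R,7S,9R,11R,12S,13S)-6,9-bis(TBS)-protected 12,13-diol, via trans-oxiranyllithium 27 (not isolated), via boronate complex 28 (not isolated), via silyloxy boronic ester 29 (not isolated), via triethylsilyl ether 30 (not isolated)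
Conditions: 26, n-BuLi, TMEDA, THF, −95 °C, 10 min; then 22, −95 → −78 °C; then TESOTf, −78 °C → rt; then NaOH, H2O2, THF/H2O, 0 °C; then PPTS (cat.), MeOH, rt
Reagents that add atoms: hydrogen peroxide, OO
Why: Tin–lithium exchange gives the trans-oxiranyllithium with retention, which adds to the boron of 22; silyl triflate activation of the epoxide oxygen then triggers a 1,2-metallate rearrangement in which C11 migrates from boron to C12 anti to the breaking C12–O bond, and peroxide oxidation replaces boron by hydroxyl with retention before the labile triethylsilyl ether is methanolysed. The closest known reaction type is the homologation of alkyl pinacol boronic esters with lithiated epoxides to give syn-1,2-diols (lithiation–borylation). No ring is closed; the oxirane is opened. C12 is set by the trans geometry of the lithiated epoxide together with the stereospecific invertive migration, while C13 (from the Sharpless epoxide) and C11 (retentive migration from 22) are carried over unchanged, so the syn-C12/C13 diol and the C11/C12 relationship do not depend on facial selection. The step needs attack at boron only and migration of the secondary alkyl group rather than a pinacol oxygen: boron is the sole electrophile in the fully silylated 22, and anti-periplanar alignment of the C11–B bond with the activated epoxide C–O bond should secure carbon migration.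

**Step 17**
Reactants: 31
Product: 32 6,9-bis(TBS)-protected 12,13-diacetate
Conditions: Ac2O, pyridine, DMAP (cat.), CH2Cl2, rt
Reagents that add atoms: acetic anhydride, CC(=O)OC(C)=O
Why: Acylation of the two free secondary hydroxyls proceeds without touching a stereocentre while the ring hydroxyls stay silylated.

**Step 18**
Reactants: 32
Product: 33 target (1R,5S,6R,7S,9R,11R,12S,13S)
Conditions: HF·pyridine, pyridine, THF, 0 °C → rt
Reagents that add atoms: none
Why: Buffered fluoride cleaves both silyl ethers, and the acetates and the three alkenes should be stable under these conditions.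

**Compound list**
1 | (S)-4-[(tert-butyldimethylsilyl)oxy]cyclopent-2-en-1-one | O=C1C=C[C@@H](O[Si](C)(C)C(C)(C)C)C1 | starting material
2 | (1-bromoethenyl)trimethylsilane | C=C(Br)[Si](C)(C)C | starting material
3 | [1-(trimethylsilyl)ethenyl]magnesium bromide | C=C([Mg]Br)[Si](C)(C)C | intermediate
4 | (3S,4S)-4-[(tert-butyldimethylsilyl)oxy]-3-[1-(trimethylsilyl)ethenyl]cyclopentan-1-one | O=C1C[C@H](C(=C)[Si](C)(C)C)[C@@H](O[Si](C)(C)C(C)(C)C)C1 | intermediate
5 | (S)-4-[1-(trimethylsilyl)ethenyl]cyclopent-2-en-1-one | O=C1C=C[C@@H](C(=C)[Si](C)(C)C)C1 | intermediate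
6 | ethyl (E)-4-oxobut-2-enoate | CCOC(=O)/C=C/C=O | starting material
7 | lithium 3-[1-(trimethylsilyl)ethenyl]cyclopenta-1,4-dien-1-olate (α′-dienolate of 5, C3 as in 5) | [Li+].[O-]C1=C[C@H](C(=C)[Si](C)(C)C)C=C1 | intermediate
8 | ethyl (2E,4R)-4-hydroxy-4-{(1R,5R)-2-oxo-5-[1-(trimethylsilyl)ethenyl]cyclopent-3-en-1-yl}but-2-enoate | CCOC(=O)/C=C/[C@@H](O)[C@@H]1C(=O)C=C[C@H]1C(=C)[Si](C)(C)C | intermediate
9 | 4-O-TBS ether of 8 | CCOC(=O)/C=C/[C@@H](O[Si](C)(C)C(C)(C)C)[C@@H]1C(=O)C=C[C@H]1C(=C)[Si](C)(C)C | intermediate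
10 | triethylsilyl enol ether from 1,4-reduction of 9 (enol ether C=C towards the ring CH2) | CCOC(=O)/C=C/[C@@H](O[Si](C)(C)C(C)(C)C)[C@@H]1C(O[Si](CC)(CC)CC)=CC[C@H]1C(=C)[Si](C)(C)C | intermediate
11 | corresponding enol triflate | CCOC(=O)/C=C/[C@@H](O[Si](C)(C)C(C)(C)C)[C@@H]1C(OS(=O)(=O)C(F)(F)F)=CC[C@H]1C(=C)[Si](C)(C)C | intermediate
12 | ethyl (2E,4R)-4-(TBS-oxy)-4-{(1S,5R)-2-methyl-5-[1-(trimethylsilyl)ethenyl]cyclopent-2-en-1-yl}but-2-enoate | CCOC(=O)/C=C/[C@@H](O[Si](C)(C)C(C)(C)C)[C@@H]1C(C)=CC[C@H]1C(=C)[Si](C)(C)C | intermediate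
13 | ethyl (3R,4R)-4-(TBS-oxy)-4-{(1S,5R)-2-methyl-5-[1-(trimethylsilyl)ethenyl]cyclopent-2-en-1-yl}-3-(pinacolboryl)butanoate | CCOC(=O)C[C@@H](B2OC(C)(C)C(C)(C)O2)[C@@H](O[Si](C)(C)C(C)(C)C)[C@@H]1C(C)=CC[C@H]1C(=C)[Si](C)(C)C | intermediate
14 | ethyl (3R,4R)-4-(TBS-oxy)-4-[(1S,5R)-5-(1-iodoethenyl)-2-methylcyclopent-2-en-1-yl]-3-(pinacolboryl)butanoate | CCOC(=O)C[C@@H](B2OC(C)(C)C(C)(C)O2)[C@@H](O[Si](C)(C)C(C)(C)C)[C@@H]1C(C)=CC[C@H]1C(I)=C | intermediate
15 | (3R,4R)-4-(TBS-oxy)-4-[(1S,5R)-5-(1-iodoethenyl)-2-methylcyclopent-2-en-1-yl]-3-(pinacolboryl)butanal | O=CC[C@@H](B2OC(C)(C)C(C)(C)O2)[C@@H](O[Si](C)(C)C(C)(C)C)[C@@H]1C(C)=CC[C@H]1C(I)=C | intermediate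
16 | (1R,5S,6R,7R,9R)-6-(TBS-oxy)-4-methyl-10-methylidene-7-(pinacolboryl)bicyclo[5.3.0]dec-3-en-9-ol (dictyol numbering) | C=C1[C@H](O)C[C@@H](B3OC(C)(C)C(C)(C)O3)[C@@H](O[Si](C)(C)C(C)(C)C)[C@@H]2C(C)=CC[C@@H]12 | intermediate
17 | 9-O-TBS ether of 16 | C=C1[C@H](O[Si](C)(C)C(C)(C)C)C[C@@H](B3OC(C)(C)C(C)(C)O3)[C@@H](O[Si](C)(C)C(C)(C)C)[C@@H]2C(C)=CC[C@@H]12 | intermediate
18 | 2,4,6-triisopropylbenzoic acid | OC(=O)c1c(C(C)C)cc(C(C)C)cc1C(C)C | starting material
19 | ethyl 2,4,6-triisopropylbenzoate | CCOC(=O)c1c(C(C)C)cc(C(C)C)cc1C(C)C | intermediate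
20 | (S)-1-lithioethyl 2,4,6-triisopropylbenzoate (sparteine complex) | C[C@H]([Li])OC(=O)c1c(C(C)C)cc(C(C)C)cc1C(C)C | intermediate
21 | lithium boronate complex of 17 with 20 (boron on C7 and on the benzoyloxy-bearing carbon) | [Li+].C=C1[C@H](O[Si](C)(C)C(C)(C)C)C[C@@H]([B-]3(OC(C)(C)C(C)(C)O3)[C@@H](C)OC(=O)c4c(C(C)C)cc(C(C)C)cc4C(C)C)[C@@H](O[Si](C)(C)C(C)(C)C)[C@@H]2C(C)=CC[C@@H]12 | intermediate
22 | (1R,5S,6R,7S,9R,11R)-6,9-bis(TBS-oxy) C11 pinacol boronic ester (ring fragment with CH(CH3)Bpin on C7) | C=C1[C@H](O[Si](C)(C)C(C)(C)C)C[C@@H]([C@@H](C)B3OC(C)(C)C(C)(C)O3)[C@@H](O[Si](C)(C)C(C)(C)C)[C@@H]2C(C)=CC[C@@H]12 | intermediate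
23 | (E)-3-(tributylstannyl)prop-2-en-1-ol | OC/C=C/[Sn](CCCC)(CCCC)CCCC | starting material
24 | [(2S,3S)-3-(tributylstannyl)oxiran-2-yl]methanol | OC[C@@H]1O[C@H]1[Sn](CCCC)(CCCC)CCCC | intermediate
25 | (2S,3S)-3-(tributylstannyl)oxirane-2-carbaldehyde | O=C[C@@H]1O[C@H]1[Sn](CCCC)(CCCC)CCCC | intermediate
26 | tributyl[(2S,3S)-3-(2-methylprop-1-en-1-yl)oxiran-2-yl]stannane | CC(C)=C[C@@H]1O[C@H]1[Sn](CCCC)(CCCC)CCCC | intermediate
27 | trans-3-(2-methylprop-1-en-1-yl)oxiran-2-yllithium (configuration of 26 retained) | CC(C)=C[C@@H]1O[C@H]1[Li] | intermediate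
28 | lithium boronate complex of 22 with 27 (boron bonded to C11 and to the oxirane carbon C12) | [Li+].C=C1[C@H](O[Si](C)(C)C(C)(C)C)C[C@@H]([C@@H](C)[B-]3(OC(C)(C)C(C)(C)O3)[C@@H]4O[C@H]4C=C(C)C)[C@@H](O[Si](C)(C)C(C)(C)C)[C@@H]2C(C)=CC[C@@H]12 | intermediate
29 | 12-pinacolboryl 13-triethylsilyl ether (C11–C12 bond formed; ring hydroxyls as TBS ethers) | C=C1[C@H](O[Si](C)(C)C(C)(C)C)C[C@@H]([C@@H](C)[C@H](B3OC(C)(C)C(C)(C)O3)[C@H](C=C(C)C)O[Si](CC)(CC)CC)[C@@H](O[Si](C)(C)C(C)(C)C)[C@@H]2C(C)=CC[C@@H]12 | intermediate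
30 | 12-hydroxy 13-triethylsilyl ether (6,9-bis-TBS) | C=C1[C@H](O[Si](C)(C)C(C)(C)C)C[C@@H]([C@@H](C)[C@H](O)[C@H](C=C(C)C)O[Si](CC)(CC)CC)[C@@H](O[Si](C)(C)C(C)(C)C)[C@@H]2C(C)=CC[C@@H]12 | intermediate
31 | (1R,5S,6R,7S,9R,11R,12S,13S)-6,9-bis(TBS-oxy)-12,13-diol | C=C1[C@H](O[Si](C)(C)C(C)(C)C)C[C@@H]([C@@H](C)[C@H](O)[C@H](C=C(C)C)O)[C@@H](O[Si](C)(C)C(C)(C)C)[C@@H]2C(C)=CC[C@@H]12 | intermediate
32 | 6,9-bis(TBS-oxy)-12,13-diacetate | C=C1[C@H](O[Si](C)(C)C(C)(C)C)C[C@@H]([C@@H](C)[C@H](OC(C)=O)[C@H](C=C(C)C)OC(C)=O)[C@@H](O[Si](C)(C)C(C)(C)C)[C@@H]2C(C)=CC[C@@H]12 | intermediate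
33 | CNP0423623.2, (1R,5S,6R,7S,9R,11R,12S,13S)-12,13-diacetoxy-6,9-dihydroxy dictyol-type diterpene | C=C1[C@H](O)C[C@@H]([C@@H](C)[C@H](OC(C)=O)[C@H](C=C(C)C)OC(C)=O)[C@@H](O)[C@@H]2C(C)=CC[C@@H]12 | target

**Step count:** 18 steps in total; longest linear sequence 14 steps (steps 1–10, 12, 16, 17, 18 from 1).

**Steps most likely to fail**

Step 16 (key step). The pre-formed oxiranyllithium may decompose by α-elimination or ring opening before the hindered secondary boronic ester captures it, or the boronate may eliminate instead of rearranging. The fallback sets out from 22 and replaces the transmetalation route by deprotonative metalation with capture as the anion forms, using a tin-free fragment. 3-Methylbut-2-enal is converted with a sulfonium ylide (Corey–Chaykovsky epoxidation) into racemic 2-(2-methylprop-1-en-1-yl)oxirane F1. Hydrolytic kinetic resolution with a chiral (salen)Co(III) catalyst leaves (S)-2-(2-methylprop-1-en-1-yl)oxirane F2. Lithium 2,2,6,6-tetramethylpiperidide is then added to a mixture of F2 and 22, so that the terminal C–H trans to the alkenyl group is lithiated in the presence of the boron electrophile. This comes back to the route at boronate complex 28, which is taken on with TESOTf, oxidation and methanolysis to 31 as in step 16.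

Step 9. The ring-closing addition may show poor facial selectivity at the aldehyde and give C9 epimers. The fallback sets out from the crude epimeric 16: Dess–Martin oxidation gives the exocyclic enone F3, and reagent-controlled reduction with (S)-2-methyl-CBS-oxazaborolidine and catecholborane should deliver the 9R alcohol, coming back at 16.

Step 4. The hydrosilylation may lose chemoselectivity between the ring enone and the enoate, or the fluoride-mediated triflation may be incomplete. The fallback sets out from 9: stoichiometric copper hydride, [(Ph3P)CuH]6, reduces only the cyclopentenone to the saturated ketone F4, and kinetic deprotonation on the CH2 side (KHMDS, −78 °C) with PhNTf2 trapping comes back at 11.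

**Further compounds**
F1 | step 16 | rac-2-(2-methylprop-1-en-1-yl)oxirane | CC(C)=CC1CO1
F2 | step 16 | (S)-2-(2-methylprop-1-en-1-yl)oxirane | CC(C)=C[C@@H]1OC1
F3 | step 9 | 9-oxo analogue of 16 (exocyclic enone, 6-O-TBS, 7-pinacolboryl) | C=C1C(=O)C[C@@H](B3OC(C)(C)C(C)(C)O3)[C@@H](O[Si](C)(C)C(C)(C)C)[C@@H]2C(C)=CC[C@@H]12
F4 | step 4 | ethyl (2E,4R)-4-(TBS-oxy)-4-{2-oxo-5-[1-(trimethylsilyl)ethenyl]cyclopentyl}but-2-enoate (ring stereocentres as in 9) | CCOC(=O)/C=C/[C@@H](O[Si](C)(C)C(C)(C)C)[C@@H]1C(=O)CC[C@H]1C(=C)[Si](C)(C)C
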